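Molar for molar, the winter flask holds as much D as X, and I carry the ratio c(D)/c(X) to two new flasks that differ from it in that ratio and in their time.

the same everywhere: X 1.9 M

| flask | D | remark | time |
|---|---|---|---|
| winter | 1.9 M | run made earlier |  |
| Saturday's | 1.30 M |  | 3.0 h |
| Thursday's | 2.70 M |  | 3.0 h |

winter run (percent of the X charged): time / min: E / % = 8.00: 0.3; 15.0: 1.7; 25.0: 6.6; 50.0: 19.8; 90.0: 31.3

(each reading ± 1 percentage point)

- percentages count the X that a species holds: one J counts as two

- which of the two there is more of at the end, counted by the X in each, Saturday's (E / J)
- which of the two there is more of at the end, counted by the X in each, Thursday's (E / J)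
- amount of E at the end, in percent of the X charged, Saturday's
- amount of E at the end, in percent of the X charged, Thursday's

In the first instants of the winter run, E reads 0.3% at 8.00 min, a gain of 0.0225 /h as a fraction of the X charged. In the middle, from 25.0 min to 50.0 min, the gain is 0.317 /h, faster than at the start, so I expect that something had to build up before E could form. From 50.0 min to 90.0 min it is 0.172 /h, slower than in the middle, although E stands at just 31.3%. I suppose the other X is going to J, which was not read.

If that gain keeps falling exponentially, its time constant is 53.5 min, and E levels off near 41.9%, a reading that carries the scatter of 1 percentage point in each point. E at this plateau over the X not in E, divided by c(D)/c(X), is 0.720; I call this the fork number, a kind of selectivity factor.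

I assume that E needs D and the rest of the X does not, so the fork number stays put when c(D) changes. I assume that both new flasks stand near the plateau at their end, but this rests on the winter time constant, which is shorter than 3.0 h, and the new flasks may run at another pace. My reckoning gives E 33.0% in Saturday's flask and 50.6% in Thursday's.

The forecast says J leads in Saturday's flask and E in Thursday's, with E at 29% and 51%, on the ground that “D favours the E branch”. Its Saturday figure stands below mine.

    Z + G → E (k = 0.0179 /M/min)
    X ⇌ Z (K = 30.0, k = 0.0343 /min)
    D → G (k = 0.0232 /min)
    E → Q (k = 1.94 × 10⁻⁴ /min)
    X + G → L (k = 0.00892 /M/min)
    2 Z → J (k = 0.00958 /M/min)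

Saturday's flask gives E 35.3% and J 46.8%; Thursday's gives E 53.4% and J 27.6%. At that end Z still holds 8.27% in Saturday's flask and 1.72% in Thursday's. Counted as before, the fork number is 0.797 in Saturday's flask and 0.806 in Thursday's, against 0.720 from the winter readings. The neighbouring flask is Thursday's read at 2.0 h, when Z still holds 6.79% and X 0.823%. Setting those two aside and sharing the remainder out by the winter fork number gives E 46.7%, and that flask reads 48.8%.

The data were computed for an exercise; scatter was added.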